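**Retrosynthetic overview**
- Target 25 comes from the bis-silylated macrocyclic lactone 20 by C6 desilylation, angeloylation and C1 desilylation.
- Key disconnection of 20: C7–C8 and C11–C12 (with the acyl C–O bond) are cut together, giving the acyclic allenyl aldehyde 18 and CO. The forward reaction is a macrocyclic allenic hetero-Pauson–Khand reaction that closes the ten-membered carbocycle and the α-methylene-γ-lactone at once and sets C7 and C8.
- Enabling feature: the C7–C8 bond is shared by the cyclodecane and the lactone ring, with the lactone oxygen on C8 and the exocyclic C11=C13 alkene on C7, which is the pattern of aldehyde + allene + CO. The cis-oxirane C4–C5 (C3 and C6 syn) and the sp2 carbon C10 fold the chain, and the C6 silyloxy centre next to C7 steers the new centres.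
- 18 is assembled from neryl acetate (C1–C6 and C15; its Z-alkene becomes the cis-oxirane), 3-bromobut-3-en-1-ol (C8–C10 and C14), and acetylene plus formaldehyde (C7, C11, C13).
- Ring order: oxirane (step 8), then cyclodecane and lactone together (step 14).

Key step: step 14

Remark: atoms are numbered as in a germacrane (ring carbons C1–C10, lactone carbons C11–C13, C14 on C10, C15 on C4), also in the acyclic intermediates; the Felkin epimer from step 10 is assumed to be separable from its C6 epimer by chromatography.

Step 1
Reactants: 1 3-bromobut-3-en-1-ol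
Product: 2 (3-bromobut-3-en-1-yloxy)triethylsilane
Conditions: TESCl, imidazole, CH2Cl2, 0 °C
Reagents that add atoms: chlorotriethylsilane, CC[Si](Cl)(CC)CC
Why: Imidazole-mediated silylation of a primary alcohol is routine and forms no stereocentre.

Step 2
Reactants: 3 neryl acetate
Product: 5 (2Z)-3-methyl-6-oxohex-2-en-1-yl acetate, via ozonide 4 (not isolated)
Conditions: O3 (1 equiv), CH2Cl2, −78 °C; then Me2S, −78 °C to rt
Reagents that add atoms: ozone, [O-][O+]=O
Why: Chemoselective ozonolysis should work because the isopropylidene alkene is more electron-rich than the alkene deactivated by the allylic acetate, so one equivalent of ozone forms ozonide 4 only there and dimethyl sulfide reduces it to the aldehyde.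

Step 3
Reactants: 5 (2Z)-3-methyl-6-oxohex-2-en-1-yl acetate; 2 (3-bromobut-3-en-1-yloxy)triethylsilane
Product: 7 (2Z)-6-hydroxy-3-methyl-7-methylidene-9-(triethylsilyloxy)non-2-en-1-yl acetate (both C1 epimers), via alkenylchromium 6 (not isolated)
Conditions: CrCl2 (4 equiv), NiCl2 (2 mol %), DMF, rt
Reagents that add atoms: none
Why: In this Nozaki–Hiyama–Kishi coupling the alkenylchromium 6 adds to the aldehyde and leaves the acetate and silyl ether untouched; the new C1 carbinol centre forms without control and is erased in step 4.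

Step 4
Reactants: 7 allylic alcohol (epimer mixture)
Product: 8 (2Z)-3-methyl-7-methylidene-6-oxo-9-(triethylsilyloxy)non-2-en-1-yl acetate
Conditions: Dess–Martin periodinane, pyridine, CH2Cl2, 0 °C
Reagents that add atoms: none
Why: Buffered Dess–Martin oxidation of a secondary allylic alcohol should give the enone without cleaving the acid-labile primary silyl ether.

Step 5
Reactants: 8 enone
Product: 9 (2Z,6S)-6-hydroxy-3-methyl-7-methylidene-9-(triethylsilyloxy)non-2-en-1-yl acetate
Conditions: (R)-2-methyl-CBS-oxazaborolidine (20 mol %), catecholborane, toluene, −78 °C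
Reagents that add atoms: none
Why: In this Corey–Bakshi–Shibata reduction the α-branched alkenyl group acts as the large substituent and the CH2 chain as the small one, so the (R)-catalyst should deliver hydride to the face that gives the 1S alcohol, and catecholborane at low temperature avoids hydroboration.

Step 6
Reactants: 9 (S)-allylic alcohol
Product: 10 (2Z,6S)-6-(tert-butyldimethylsilyloxy)-3-methyl-7-methylidene-9-(triethylsilyloxy)non-2-en-1-yl acetate
Conditions: TBSCl, imidazole, DMF, rt
Reagents that add atoms: tert-butyldimethylsilyl chloride, CC(C)(C)[Si](C)(C)Cl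
Why: Standard silylation of a secondary allylic alcohol proceeds with retention because the C–O bond is not touched.

Step 7
Reactants: 10 silyl ether acetate
Product: 11 (2Z,6S)-6-(tert-butyldimethylsilyloxy)-3-methyl-7-methylidene-9-(triethylsilyloxy)non-2-en-1-ol
Conditions: K2CO3 (20 mol %), MeOH, 0 °C
Reagents that add atoms: none
Why: Base-catalysed transesterification removes the acetate under conditions that both silyl ethers should survive when the reaction is kept cold and short.

Step 8
Reactants: 11 (Z)-allylic alcohol
Product: 12 [(2S,3R)-3-[(3S)-3-(tert-butyldimethylsilyloxy)-4-methylidene-6-(triethylsilyloxy)hexyl]-3-methyloxiran-2-yl]methanol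
Conditions: Ti(OiPr)4 (10 mol %), L-(+)-diethyl tartrate (12 mol %), tBuOOH, 4 Å molecular sieves, CH2Cl2, −20 °C
Reagents that add atoms: tert-butyl hydroperoxide, CC(C)(C)OO
Why: In this Sharpless asymmetric epoxidation only the free allylic alcohol binds titanium, L-(+)-diethyl tartrate should direct oxygen to the face that gives the (4R,5S) oxirane as it does with nerol, and the Z-alkene fixes C3 and C6 cis on the ring.

Step 9
Reactants: 12 epoxy alcohol
Product: 13 (2R,3R)-3-[(3S)-3-(tert-butyldimethylsilyloxy)-4-methylidene-6-(triethylsilyloxy)hexyl]-3-methyloxirane-2-carbaldehyde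
Conditions: Dess–Martin periodinane, pyridine, CH2Cl2, 0 °C
Reagents that add atoms: none
Why: Buffered Dess–Martin oxidation converts 2,3-epoxy alcohols into epoxy aldehydes without epimerisation; the C5 descriptor changes only through the priority rules.

Step 10
Reactants: 13 epoxy aldehyde
Product: 14 (1S)-1-[(2S,3R)-3-[(3S)-3-(tert-butyldimethylsilyloxy)-4-methylidene-6-(triethylsilyloxy)hexyl]-3-methyloxiran-2-yl]prop-2-yn-1-ol
Conditions: ethynylmagnesium bromide, THF, −78 °C
Reagents that add atoms: ethynylmagnesium bromide, C#C[Mg]Br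
Why: In this Felkin–Anh addition to an α,β-epoxy aldehyde the Grignard reagent approaches anti to the oxirane C5–O bond and past the hydrogen on C5, which should give the anti epoxy alcohol with the 6S configuration as the major epimer.

Step 11
Reactants: 14 propargylic alcohol
Product: 15 triethylsilyl ether of 14
Conditions: TESCl, imidazole, DMAP (cat.), CH2Cl2, 0 °C to rt
Reagents that add atoms: chlorotriethylsilane, CC[Si](Cl)(CC)CC
Why: Silylation of the secondary propargylic alcohol installs the bulky, non-ionisable group needed on C6 in step 14 and leaves the configuration unchanged.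

Step 12
Reactants: 15 terminal alkyne
Product: 17 allene (buta-2,3-dien-1-yl silyl ether), via propargylic amine 16 (not isolated)
Conditions: CuI (50 mol %), paraformaldehyde, dicyclohexylamine, 1,4-dioxane, reflux
Reagents that add atoms: paraformaldehyde (as formaldehyde), C=O
Why: In this Crabbé homologation a Mannich reaction gives amine 16 and a copper-assisted 1,5-hydride shift from an N-cyclohexyl C–H to C7 with loss of the imine gives the terminal allene, without involving any stereocentre.

Step 13
Reactants: 17 allene with primary triethylsilyl ether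
Product: 18 allenyl aldehyde
Conditions: (COCl)2, DMSO, CH2Cl2, −78 to −40 °C; then Et3N, −78 °C, cold work-up
Reagents that add atoms: none
Why: Swern oxidation applied directly to a primary triethylsilyl ether is selective because chlorodimethylsulfonium chloride attacks only the unhindered primary Si–O bond, the secondary silyl ethers stay, and a cold quench should keep the β,γ-unsaturated aldehyde out of conjugation.

Step 14
Reactants: 18 allenyl aldehyde
Product: 20 (1S,4R,5S,6S,7R,8S)-1-(tert-butyldimethylsilyloxy)-4,5-epoxy-6-(triethylsilyloxy)germacra-10(14),11(13)-dien-8,12-olide, via oxaruthenacycle 19 (not isolated)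
Conditions: Ru3(CO)12 (10 mol %), CO (20 atm), 1,4-dioxane, 0.002 molar by slow addition of 18, 120 °C
Reagents that add atoms: carbon monoxide, [C-]#[O+]
Why: Proposed new method: zerovalent ruthenium carbonyl binds the aldehyde and the internal allene π-bond C7=C11, oxidative cyclisation gives oxaruthenacycle 19 and forms C7–C8, CO inserts into the Ru–C11 bond and forms C11–C12, and reductive elimination of the acyl–oxygen bond releases 20 and the catalyst. The closest known reaction type is the Ru3(CO)12-catalysed hetero-Pauson–Khand cyclocarbonylation of tethered allenyl aldehydes to fused α-methylene-γ-butyrolactones, supported by the untethered ruthenium-catalysed ketone/alkene/CO [2+2+1]; what is new is that the tether closes a ten-membered instead of a five- or six-membered carbocycle. The cyclodecane ring closes by C–C bond formation with both reacting π-bonds exocyclic to it (10-exo at the trigonal allene carbon C7), and the lactone is assembled as the [2+2+1] ring from C7–C11, C8=O and CO with C13 left as the exocyclic methylene. C7 is controlled by the C6 stereocentre: in the reactive rotamer C6–H lies in the allene plane, the bulky Et3SiO group is anti to ruthenium and the C5 tether is on the metal-bound face, which should give the 6S,7R relation. C8 is set in the same oxidative cyclisation, where the C6 and C9 ring bonds take the trans arrangement on the metallacycle that lets the eight-atom tether span it without transannular strain, so H7 and H8 end anti and the lactone is trans-fused (7R,8S). The step needs ring closure over oligomerisation and reaction at the internal rather than the terminal allene π-bond; high dilution, the fold imposed by the cis-oxirane C4–C5 and sp2 C10, and the strained twelve-membered ring that the terminal mode would require are what should secure this.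

Step 15
Reactants: 20 bis-silylated lactone
Product: 21 (1S,4R,5S,6S,7S,8S)-1-(tert-butyldimethylsilyloxy)-4,5-epoxy-6-hydroxygermacra-10(14),11(13)-dien-8,12-olide
Conditions: HF·pyridine, pyridine, THF, 0 °C
Reagents that add atoms: none
Why: Selective desilylation should work because a secondary triethylsilyl ether is cleaved by buffered HF·pyridine much faster than a secondary tert-butyldimethylsilyl ether; the C7 descriptor changes only through the priority rules.

Step 16
Reactants: 21 C6 alcohol; 22 angelic acid
Product: 24 (1S,4R,5S,6S,7R,8S)-6-angeloyloxy-1-(tert-butyldimethylsilyloxy)-4,5-epoxygermacra-10(14),11(13)-dien-8,12-olide, via mixed anhydride 23 (not isolated)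
Conditions: 22, 2,4,6-trichlorobenzoyl chloride, Et3N, toluene, rt; then 21, toluene, 80 °C
Reagents that add atoms: none
Why: In this Yamaguchi esterification run without DMAP the mixed anhydride 23 acylates the hindered C6 alcohol on heating, and leaving out the nucleophilic catalyst should keep the Z (angelate) geometry from isomerising to the tiglate.

Step 17
Reactants: 24 silylated angelate
Product: 25 (1S,4R,5S,6S,7R,8S)-6-angeloyloxy-4,5-epoxy-1-hydroxygermacra-10(14),11(13)-dien-8,12-olide (CNP0104965.1)
Conditions: HF·pyridine, pyridine, THF, 0 °C to rt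
Reagents that add atoms: none
Why: Buffered fluoride desilylation of the allylic silyl ether is non-basic and should free the C1 alcohol without conjugate addition to the α-methylene lactone or opening of the oxirane.

**Compound list**
1 | 3-bromobut-3-en-1-ol | C=C(Br)CCO | starting material
2 | (3-bromobut-3-en-1-yloxy)triethylsilane | C=C(Br)CCO[Si](CC)(CC)CC | intermediate
3 | neryl acetate, (2Z)-3,7-dimethylocta-2,6-dien-1-yl acetate | CC(C)=CCC/C(C)=C\COC(C)=O | starting material
4 | ozonide of 3 at the 6,7-alkene, (2Z)-5-(5,5-dimethyl-1,2,4-trioxolan-3-yl)-3-methylpent-2-en-1-yl acetate | CC1(C)OOC(CC/C(C)=C\COC(C)=O)O1 | intermediate (not isolated)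
5 | (2Z)-3-methyl-6-oxohex-2-en-1-yl acetate | O=CCC/C(C)=C\COC(C)=O | intermediate
6 | dichloro[4-(triethylsilyloxy)but-1-en-2-yl]chromium | C=C(CCO[Si](CC)(CC)CC)[Cr](Cl)Cl | intermediate (not isolated)
7 | (2Z)-6-hydroxy-3-methyl-7-methylidene-9-(triethylsilyloxy)non-2-en-1-yl acetate, both epimers at the carbinol carbon | C=C(CCO[Si](CC)(CC)CC)C(O)CC/C(C)=C\COC(C)=O | intermediate
8 | (2Z)-3-methyl-7-methylidene-6-oxo-9-(triethylsilyloxy)non-2-en-1-yl acetate | C=C(CCO[Si](CC)(CC)CC)C(=O)CC/C(C)=C\COC(C)=O | intermediate
9 | (2Z,6S)-6-hydroxy-3-methyl-7-methylidene-9-(triethylsilyloxy)non-2-en-1-yl acetate | C=C(CCO[Si](CC)(CC)CC)[C@@H](O)CC/C(C)=C\COC(C)=O | intermediate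
10 | (2Z,6S)-6-(tert-butyldimethylsilyloxy)-3-methyl-7-methylidene-9-(triethylsilyloxy)non-2-en-1-yl acetate | C=C(CCO[Si](CC)(CC)CC)[C@@H](O[Si](C)(C)C(C)(C)C)CC/C(C)=C\COC(C)=O | intermediate
11 | (2Z,6S)-6-(tert-butyldimethylsilyloxy)-3-methyl-7-methylidene-9-(triethylsilyloxy)non-2-en-1-ol | C=C(CCO[Si](CC)(CC)CC)[C@@H](O[Si](C)(C)C(C)(C)C)CC/C(C)=C\CO | intermediate
12 | [(2S,3R)-3-[(3S)-3-(tert-butyldimethylsilyloxy)-4-methylidene-6-(triethylsilyloxy)hexyl]-3-methyloxiran-2-yl]methanol | C=C(CCO[Si](CC)(CC)CC)[C@@H](O[Si](C)(C)C(C)(C)C)CC[C@@]1(C)O[C@H]1CO | intermediate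
13 | (2R,3R)-3-[(3S)-3-(tert-butyldimethylsilyloxy)-4-methylidene-6-(triethylsilyloxy)hexyl]-3-methyloxirane-2-carbaldehyde | C=C(CCO[Si](CC)(CC)CC)[C@@H](O[Si](C)(C)C(C)(C)C)CC[C@@]1(C)O[C@H]1C=O | intermediate
14 | (1S)-1-[(2S,3R)-3-[(3S)-3-(tert-butyldimethylsilyloxy)-4-methylidene-6-(triethylsilyloxy)hexyl]-3-methyloxiran-2-yl]prop-2-yn-1-ol | C=C(CCO[Si](CC)(CC)CC)[C@@H](O[Si](C)(C)C(C)(C)C)CC[C@@]1(C)O[C@H]1[C@@H](O)C#C | intermediate
15 | triethylsilyl ether of 14 at the propargylic oxygen (6S) | C=C(CCO[Si](CC)(CC)CC)[C@@H](O[Si](C)(C)C(C)(C)C)CC[C@@]1(C)O[C@H]1[C@@H](O[Si](CC)(CC)CC)C#C | intermediate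
16 | Mannich base of 15, carrying CH2N(cyclohexyl)2 on the alkyne terminus | C=C(CCO[Si](CC)(CC)CC)[C@@H](O[Si](C)(C)C(C)(C)C)CC[C@@]1(C)O[C@H]1[C@@H](O[Si](CC)(CC)CC)C#CCN(C2CCCCC2)C2CCCCC2 | intermediate (not isolated)
17 | allene, triethyl{[(1S)-1-[(2S,3R)-3-[(3S)-3-(tert-butyldimethylsilyloxy)-4-methylidene-6-(triethylsilyloxy)hexyl]-3-methyloxiran-2-yl]buta-2,3-dien-1-yl]oxy}silane | C=C(CCO[Si](CC)(CC)CC)[C@@H](O[Si](C)(C)C(C)(C)C)CC[C@@]1(C)O[C@H]1[C@@H](O[Si](CC)(CC)CC)C=C=C | intermediate
18 | allenyl aldehyde, (4S)-4-(tert-butyldimethylsilyloxy)-3-methylidene-6-[(2R,3S)-2-methyl-3-[(1S)-1-(triethylsilyloxy)buta-2,3-dien-1-yl]oxiran-2-yl]hexanal | O=CCC(=C)[C@@H](O[Si](C)(C)C(C)(C)C)CC[C@@]1(C)O[C@H]1[C@@H](O[Si](CC)(CC)CC)C=C=C | intermediate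
19 | oxaruthenacycle with the five-membered ring Ru–O–C8–C7–C11, carbonyl ligands on ruthenium not drawn | C=C1[Ru]O[C@H]2CC(=C)[C@@H](O[Si](C)(C)C(C)(C)C)CC[C@@]3(C)O[C@H]3[C@@H](O[Si](CC)(CC)CC)[C@H]12 | intermediate (not isolated)
20 | (1S,4R,5S,6S,7R,8S)-1-(tert-butyldimethylsilyloxy)-4,5-epoxy-6-(triethylsilyloxy)germacra-10(14),11(13)-dien-8,12-olide | C=C1C(=O)O[C@H]2CC(=C)[C@@H](O[Si](C)(C)C(C)(C)C)CC[C@@]3(C)O[C@H]3[C@@H](O[Si](CC)(CC)CC)[C@H]12 | intermediate
21 | (1S,4R,5S,6S,7S,8S)-1-(tert-butyldimethylsilyloxy)-4,5-epoxy-6-hydroxygermacra-10(14),11(13)-dien-8,12-olide | C=C1C(=O)O[C@H]2CC(=C)[C@@H](O[Si](C)(C)C(C)(C)C)CC[C@@]3(C)O[C@H]3[C@@H](O)[C@H]12 | intermediate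
22 | angelic acid, (2Z)-2-methylbut-2-enoic acid | C/C=C(/C)C(=O)O | starting material
23 | angelic 2,4,6-trichlorobenzoic anhydride | C/C=C(/C)C(=O)OC(=O)c1c(Cl)cc(Cl)cc1Cl | intermediate (not isolated)
24 | (1S,4R,5S,6S,7R,8S)-6-angeloyloxy-1-(tert-butyldimethylsilyloxy)-4,5-epoxygermacra-10(14),11(13)-dien-8,12-olide | C=C1C(=O)O[C@H]2CC(=C)[C@@H](O[Si](C)(C)C(C)(C)C)CC[C@@]3(C)O[C@H]3[C@@H](OC(=O)/C(C)=C\C)[C@H]12 | intermediate
25 | (1S,4R,5S,6S,7R,8S)-6-angeloyloxy-4,5-epoxy-1-hydroxygermacra-10(14),11(13)-dien-8,12-olide | C=C1C(=O)O[C@H]2CC(=C)[C@@H](O)CC[C@@]3(C)O[C@H]3[C@@H](OC(=O)/C(C)=C\C)[C@H]12 | target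

**Step count**
Total: 17 steps. Longest linear sequence: 16 steps (steps 2 to 17, from neryl acetate).

**Steps most likely to fail**

Step 14. The ring closure may lose to oligomerisation, the terminal allene π-bond may react instead of the internal one, facial control at C7 and C8 may be poor, and ruthenium hydrides may move the C10=C14 double bond into conjugation with the aldehyde. The fallback uses known chemistry, sets out from 15 and comes back at 20: the ten-membered ring is closed by a chromium-mediated allylation and the lactone by a separate palladium-catalysed carbonylation. Alkyne 15 is hydroxymethylated (nBuLi, THF, −78 °C, then paraformaldehyde) to the propargylic alcohol F1. Hydroxyl-directed trans-hydrostannation ([Cp*RuCl]4 cat., Bu3SnH, CH2Cl2) places tin on C11 and gives the (Z)-alkenylstannane F2, and iodine (CH2Cl2, 0 °C) converts it into the (Z)-alkenyl iodide F3. CBr4/PPh3 gives the allylic bromide F4, and Swern oxidation of the primary silyl ether as in step 13 gives the aldehyde F5. CrCl2 in THF at high dilution, without nickel so that only the allylic bromide is reduced, should close the ring through the chair transition state of the allylchromium and give the anti homoallylic alcohol, the macrocyclic iodo alcohol F6. Pd(PPh3)4 (cat.), CO (1 atm), K2CO3 in THF then closes the lactone to 20.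

Step 13. The amine base of the quench may move the C10=C14 double bond into conjugation with the new aldehyde, and the secondary silyl ether may be cleaved in part. The fallback sets out from 17 and comes back at 18: the primary silyl ether is first removed under mild acid (PPTS cat., MeOH/CH2Cl2, −20 °C) to give the primary alcohol F7, which is oxidised without amine base (Dess–Martin periodinane, NaHCO3, CH2Cl2, 0 °C) and used at once.

Step 10. The Grignard addition may show poor facial selectivity, which costs material at C6. The fallback sets out from 14 (as the epimer mixture) and comes back at 14: Dess–Martin oxidation gives the ethynyl ketone F8, and reagent-controlled reduction with (R)-2-methyl-CBS-oxazaborolidine and catecholborane, in which the ethynyl group acts as the small substituent, should return the 6S alcohol.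

Further compounds
F1 | step 14 | propargylic alcohol, hydroxymethylated alkyne from 15 | C=C(CCO[Si](CC)(CC)CC)[C@@H](O[Si](C)(C)C(C)(C)C)CC[C@@]1(C)O[C@H]1[C@@H](O[Si](CC)(CC)CC)C#CCO
F2 | step 14 | (Z)-alkenylstannane with tributyltin on C11 | C=C(CCO[Si](CC)(CC)CC)[C@@H](O[Si](C)(C)C(C)(C)C)CC[C@@]1(C)O[C@H]1[C@@H](O[Si](CC)(CC)CC)/C=C(/CO)[Sn](CCCC)(CCCC)CCCC
F3 | step 14 | (Z)-alkenyl iodide with iodine on C11 and free C13 alcohol | C=C(CCO[Si](CC)(CC)CC)[C@@H](O[Si](C)(C)C(C)(C)C)CC[C@@]1(C)O[C@H]1[C@@H](O[Si](CC)(CC)CC)/C=C(/CO)I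
F4 | step 14 | allylic bromide of F3 | C=C(CCO[Si](CC)(CC)CC)[C@@H](O[Si](C)(C)C(C)(C)C)CC[C@@]1(C)O[C@H]1[C@@H](O[Si](CC)(CC)CC)/C=C(/CBr)I
F5 | step 14 | aldehyde carrying the 2-iodoallyl bromide unit | O=CCC(=C)[C@@H](O[Si](C)(C)C(C)(C)C)CC[C@@]1(C)O[C@H]1[C@@H](O[Si](CC)(CC)CC)/C=C(/CBr)I
F6 | step 14 | macrocyclic iodo alcohol, ten-membered ring with 8-hydroxy and 1-iodovinyl on C7 | O[C@H]2CC(=C)[C@@H](O[Si](C)(C)C(C)(C)C)CC[C@@]3(C)O[C@H]3[C@@H](O[Si](CC)(CC)CC)[C@@H]2C(I)=C
F7 | step 13 | primary alcohol from 17 | OCCC(=C)[C@@H](O[Si](C)(C)C(C)(C)C)CC[C@@]1(C)O[C@H]1[C@@H](O[Si](CC)(CC)CC)C=C=C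
F8 | step 10 | ethynyl ketone from 14 | C=C(CCO[Si](CC)(CC)CC)[C@@H](O[Si](C)(C)C(C)(C)C)CC[C@@]1(C)O[C@H]1C(=O)C#C
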